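**Plan**

- Numbering of the quinone: C1 is the carbonyl between the docosyl- and methoxy-bearing carbons, then C2 (OMe), C3 (H), C4 (carbonyl), C5 (Me), C6 (docosyl). C2–C3 is a masked methoxyacetylene and the C4 oxygen lies meta to the C2 oxygen, the 3-alkoxyphenol pattern that a vinylketene–ynol ether benzannulation delivers; at the phenol stage C1 carries only hydrogen.
- Retrosynthesis: the C1 oxygen is removed first (para-oxidation of a phenol). The benzene ring is then cut at C1–C2, C3–C4 and C4–C5 into 3-docosyl-4-methylcyclobutenone (C4, C5, C6, C1) and methoxyacetylene (C2, C3). The cyclobutenone is cut at two ring bonds into tetracos-1-yne and a propanamide-derived keteniminium ion, and the alkyne at its propargylic C–C bond into 1-bromodocosane and acetylide.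
- Forward: the chain is joined to acetylide, the four-membered ring is made by a [2+2] cycloaddition, the six-membered ring arises by ring opening, [2+2], ring opening and 6π closure, and oxidation at C1 gives the quinone.
- Stereochemistry: the target has no stereocentre and no stereogenic double bond. The single sp3 centre of the cyclobutenone is made racemic and disappears on aromatisation.

Key step: step 4

Assumption: the side chain is the unbranched C22 (docosyl) chain; lithium acetylide–ethylenediamine complex and (for one fallback) ethoxyacetylene are taken as purchasable.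

**Route**

Step 1
Reactants: 1 1-bromodocosane; 2 lithium acetylide–ethylenediamine complex
Product: 3 tetracos-1-yne
Conditions: LiC≡CH·H2NCH2CH2NH2 (1.5 equiv), DMSO/THF, 10 °C → rt
Reagents that add atoms: none
Why: SN2 alkylation of the complexed lithium acetylide by an unhindered primary bromide in a dipolar aprotic medium is a standard terminal-alkyne synthesis and should stop at mono-alkylation.

Step 2
Reactants: 3 tetracos-1-yne; 4 N,N-dimethylpropanamide
Product: 7 racemic 3-docosyl-4-methylcyclobut-2-en-1-one, via keteniminium triflate 5 (not isolated), via cyclobuteniminium triflate 6 (not isolated)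
Conditions: Tf2O (1.3 equiv), 2,4,6-collidine (1.3 equiv), ClCH2CH2Cl, −20 °C → 80 °C; then H2O, 80 °C
Reagents that add atoms: water, O
Why: Ghosez keteniminium–alkyne [2+2] cycloaddition, in which the unsubstituted alkyne carbon of 3 attacks the central carbon of keteniminium ion 5 so that docosyl ends at C3 and the amide-derived CH(CH3) at C4 of iminium salt 6, which water hydrolyses to the enone; the C4 centre forms as a racemate and needs no control.

Step 3
Reactants: 8 chloroacetaldehyde dimethyl acetal
Product: 10 methoxyacetylene, via sodium methoxyacetylide 9 (not isolated)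
Conditions: NaNH2 (3 equiv), liq. NH3, −33 °C; NH3 evaporated; then satd aq NaCl, −70 °C → rt, distilled into cold toluene and used at once
Reagents that add atoms: none
Why: Twofold base-induced elimination (methanol, then HCl) of the chloroacetal by NaNH2 in liquid ammonia gives the sodium alkoxyacetylide, and cold aqueous protonation releases the ynol ether, the classical alkoxyacetylene preparation.

Step 4
Reactants: 7 racemic 3-docosyl-4-methylcyclobut-2-en-1-one; 10 methoxyacetylene
Product: 15 3-docosyl-5-methoxy-2-methylphenol, via vinylketene 11 (not isolated), via 4-vinylcyclobutenone 12 (not isolated), via dienylketene 13 (not isolated), via cyclohexa-2,4-dienone 14 (not isolated)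
Conditions: 10 (3 equiv), toluene, sealed tube, 80 °C → 110 °C
Reagents that add atoms: none
Why: Heating opens 7 by conrotatory 4π electrocyclic cleavage of its C1–C4 bond to vinylketene 11, whose ketene C=C adds methoxyacetylene 10 in a [2+2] cycloaddition to give 4-vinylcyclobutenone 12; this opens again to dienylketene 13, which closes to dienone 14 and tautomerises to phenol 15, so that every atom of 7 and 10 ends in 15. The closest known reaction type is the Danheiser benzannulation of cyclobutenones with alkoxyacetylenes. The six-membered ring is closed by a thermal disrotatory 6π electrocyclisation of 13 that joins the ketene carbon (quinone C4) to the methyl-bearing terminus (C5), after the [2+2] step has made C3–C4 and C1–C2. No stereocentre survives: the sp3 centres of 12 and 14 are erased by ring opening and enolisation, and the alkene geometry of 11 and 13 is immaterial because the reversible opening of 12 feeds the isomer that can cyclise. The selectivity needed is the regiochemistry of the ketene–alkyne [2+2], and polarity secures it: the unsubstituted, nucleophilic carbon of the ynol ether attacks the electrophilic ketene carbon, which places OMe meta to the new hydroxyl and leaves hydrogen at C1 and C3. The adjacency of docosyl and methyl is fixed beforehand by the substitution pattern of 7.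

Step 5
Reactants: 15 3-docosyl-5-methoxy-2-methylphenol
Product: 16 6-docosyl-2-methoxy-5-methyl-1,4-benzoquinone
Conditions: (KSO3)2NO (2.5 equiv), aq KH2PO4, MeN(C8H17)3Cl (cat.), CH2Cl2/H2O, rt
Reagents that add atoms: potassium nitrosodisulfonate (Fremy's salt), [K+].[K+].[O-]S(=O)(=O)N([O])S(=O)(=O)[O-]
Why: Teuber oxidation, in which one nitrosodisulfonate radical removes the phenolic hydrogen and a second couples through oxygen at the free para carbon (quinone C1), after which loss of imidodisulfonate gives the para-quinone; a phenol with an open para position is expected to give the 1,4-quinone in preference to the ortho-quinone.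

**Compound list**

1 | 1-bromodocosane | CCCCCCCCCCCCCCCCCCCCCCBr | starting material
2 | lithium acetylide–ethylenediamine complex | [Li+].[C-]#C.NCCN | starting material
3 | tetracos-1-yne | CCCCCCCCCCCCCCCCCCCCCCC#C | intermediate
4 | N,N-dimethylpropanamide | CCC(=O)N(C)C | starting material
5 | N-methyl-N-(prop-1-en-1-ylidene)methanaminium trifluoromethanesulfonate (keteniminium triflate) | CC=C=[N+](C)C.[O-]S(=O)(=O)C(F)(F)F | intermediate
6 | N-(3-docosyl-4-methylcyclobut-2-en-1-ylidene)-N-methylmethanaminium trifluoromethanesulfonate, racemic | CC1C(=[N+](C)C)C=C1CCCCCCCCCCCCCCCCCCCCCC.[O-]S(=O)(=O)C(F)(F)F | intermediate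
7 | 3-docosyl-4-methylcyclobut-2-en-1-one, racemic | CC1C(=O)C=C1CCCCCCCCCCCCCCCCCCCCCC | intermediate
8 | chloroacetaldehyde dimethyl acetal (2-chloro-1,1-dimethoxyethane) | COC(CCl)OC | starting material
9 | sodium methoxyacetylide | [Na+].[C-]#COC | intermediate
10 | methoxyacetylene (methoxyethyne) | COC#C | intermediate
11 | (3E)-3-docosylpenta-1,3-dien-1-one (vinylketene) | C/C=C(/C=C=O)CCCCCCCCCCCCCCCCCCCCCC | intermediate
12 | 3-methoxy-4-[(2E)-pentacos-2-en-3-yl]cyclobut-2-en-1-one, racemic | COC1=CC(=O)C1/C(CCCCCCCCCCCCCCCCCCCCCC)=C/C | intermediate
13 | (3E,5E)-5-docosyl-3-methoxyhepta-1,3,5-trien-1-one (dienylketene) | O=C=C/C(OC)=C\C(CCCCCCCCCCCCCCCCCCCCCC)=C\C | intermediate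
14 | 5-docosyl-3-methoxy-6-methylcyclohexa-2,4-dien-1-one, racemic | COC1=CC(=O)C(C)C(CCCCCCCCCCCCCCCCCCCCCC)=C1 | intermediate
15 | 3-docosyl-5-methoxy-2-methylphenol | COc1cc(O)c(C)c(CCCCCCCCCCCCCCCCCCCCCC)c1 | intermediate
16 | 6-docosyl-2-methoxy-5-methyl-1,4-benzoquinone (3-docosyl-5-methoxy-2-methylcyclohexa-2,5-diene-1,4-dione) | CCCCCCCCCCCCCCCCCCCCCCC1=C(C)C(=O)C=C(OC)C1=O | target

**Step count**

Total: 5 steps. Longest linear sequence: 4 steps (steps 1, 2, 4, 5); step 3 is a one-step branch that supplies the two-carbon partner.

**Steps most likely to fail**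

1. Step 4. The low-boiling ynol ether may escape or oligomerise before the cyclobutenone has opened at 80 °C, and the vinylketene may acylate the product phenol, so the annulation could stall. The fallback generates the same vinylketene photochemically at room temperature from a diazo ketone. It sets out from 1-bromodocosane 1 and methoxyacetylene 10 and comes back at phenol 15. Compound 1 would alkylate the sodium enolate of dimethyl (2-oxopropyl)phosphonate (NaH, DMF) to give dimethyl (2-oxopentacosan-3-yl)phosphonate F1. Horner–Wadsworth–Emmons reaction of F1 with acetaldehyde (NaH, THF) should give (3E)-3-docosylpent-3-en-2-one F2; either alkene geometry serves. Kinetic enolisation at the methyl group with LiN(SiMe3)2 at −78 °C and trapping with 2,2,2-trifluoroethyl trifluoroacetate would give (5E)-5-docosyl-1,1,1-trifluorohept-5-ene-2,4-dione F3. Detrifluoroacetylative diazo transfer (MsN3, Et3N, H2O, MeCN) then gives (3E)-1-diazo-3-docosylpent-3-en-2-one F4. Irradiation of F4 with 10 in ClCH2CH2Cl at or below room temperature should trigger a Wolff rearrangement to vinylketene 11, which is captured by 10 as 12. Brief warming to 80 °C then carries 12 through 13 and 14 to 15.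

2. Step 2. The monosubstituted keteniminium ion may condense with itself faster than the unactivated alkyne captures it, and the amine base may shift the ring double bond of the product. The fallback builds the cyclobutenone by carbonyl addition and transposition; it sets out from 1-bromodocosane 1 and comes back at cyclobutenone 7. Compound 1 is converted with Mg in THF into docosylmagnesium bromide F5. Separately, propanoyl chloride and Et3N generate methylketene F6, which undergoes [2+2] cycloaddition with ethoxyacetylene to give 3-ethoxy-4-methylcyclobut-2-en-1-one F7. Addition of F5 to the carbonyl group of F7 (THF, −78 °C) gives 1-docosyl-3-ethoxy-4-methylcyclobut-2-en-1-ol F8. Dilute aqueous HCl ionises the tertiary allylic alcohol and hydrolyses the enol ether with 1,3-carbonyl transposition, giving 7.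

3. Step 5. The waxy phenol may transfer poorly to the aqueous radical oxidant, leading to slow conversion, attack ortho to the hydroxyl or over-oxidation. The fallback is a homogeneous two-electron oxidation through a quinone monoketal; it sets out from phenol 15 and comes back at quinone 16. Treatment of 15 with PhI(OAc)2 (2.2 equiv) in MeOH/CH2Cl2 at 0 °C should add methanol twice at the para carbon to give 3-docosyl-4,4,5-trimethoxy-2-methylcyclohexa-2,5-dien-1-one F9. Mild aqueous acid (dilute HCl, THF/H2O, rt) then hydrolyses the ketal of F9 to 16 while the vinylogous ester methoxy group stays in place.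

**Further compounds**

F1 | step 4 | dimethyl (2-oxopentacosan-3-yl)phosphonate, racemic | CCCCCCCCCCCCCCCCCCCCCCC(C(C)=O)P(=O)(OC)OC
F2 | step 4 | (3E)-3-docosylpent-3-en-2-one | C/C=C(\CCCCCCCCCCCCCCCCCCCCCC)C(C)=O
F3 | step 4 | (5E)-5-docosyl-1,1,1-trifluorohept-5-ene-2,4-dione | C/C=C(\CCCCCCCCCCCCCCCCCCCCCC)C(=O)CC(=O)C(F)(F)F
F4 | step 4 | (3E)-1-diazo-3-docosylpent-3-en-2-one | C/C=C(\CCCCCCCCCCCCCCCCCCCCCC)C(=O)C=[N+]=[N-]
F5 | step 2 | docosylmagnesium bromide | CCCCCCCCCCCCCCCCCCCCCC[Mg]Br
F6 | step 2 | methylketene (prop-1-en-1-one) | CC=C=O
F7 | step 2 | 3-ethoxy-4-methylcyclobut-2-en-1-one, racemic | CCOC1=CC(=O)C1C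
F8 | step 2 | 1-docosyl-3-ethoxy-4-methylcyclobut-2-en-1-ol, racemic mixture of diastereomers | CCCCCCCCCCCCCCCCCCCCCCC1(O)C=C(OCC)C1C
F9 | step 5 | 3-docosyl-4,4,5-trimethoxy-2-methylcyclohexa-2,5-dien-1-one | COC1=CC(=O)C(C)=C(CCCCCCCCCCCCCCCCCCCCCC)C1(OC)OC
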